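**Plan**

- Retrosynthesis: the ester C–O bond is cut last and the C-4 carbinol goes back to an enone. The ring-fusion bond C-3a–C-8a of the hydroazulene is then traced back to bond C-8a–C-4a of a cis-decalin (a bond absent from the target) that carries a C-1 mesylate and a C-8a hydroxyl. The glycol goes back to a ring-fusion olefin, the isopropyl carbinol to an enone, and the decalin to a cyclohexanone by the two Robinson bonds.
- Forward: ring B (a chiral-pool cyclohexanone) is annulated to the octalone and oxygenated at C-2, C-1 and C-8a. One 1,2-shift then contracts ring A to the cyclopentane and expands ring B to the cycloheptanone. Dehydrogenation, reduction and acylation finish the route.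
- Enabling feature: in the seven-membered ring the oxygenated carbon C-4 is bonded to methine C-3a, which carries both the quaternary ring-fusion carbon C-8a and the tertiary carbinol C-3. The array O–C-4/C-3a/C-8a is the retron of a pinacol-type shift, and because C-3a belongs to both rings, the shift makes the five- and the seven-membered ring together.
- Stereochemistry: C-8a comes from a Michael addition controlled by (R)-1-phenylethylamine; the ring methyl of (R)-3-methylcyclohexanone is a disposable handle that turns the minor isomer into a separable diastereomer. C-3 is set by axial addition, the glycol by hydroxyl-directed osmylation, C-3a by inversion at the migration terminus, and C-4 by hydroxyl-directed hydride delivery.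

Key step: step 8

Assumption: azulene numbering is used for the bicyclo[5.3.0]decanes and naphthalene numbering for the decalins; ketone 6 is used as its C-2 epimer mixture because C-2 is re-set in step 3.

**Route**

Step 1
Reactants: 1 (R)-3-methylcyclohexanone; 2 ethyl formate
Product: 3 (5R)-2-(hydroxymethylidene)-5-methylcyclohexan-1-one
Conditions: NaOMe, toluene, 0 °C to rt; then aq HCl
Reagents that add atoms: ethyl formate, CCOC=O
Why: Crossed Claisen condensation (formylation) under equilibrating conditions should take place at the less hindered C-6 methylene, remote from the ring methyl, and the stereocenter is not touched.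

Step 2
Reactants: 3 (5R)-2-(hydroxymethylidene)-5-methylcyclohexan-1-one; 4 iodomethane
Product: 6 (5R)-2,5-dimethylcyclohexan-1-one (C-2 epimers), via formyl ketone 5 (not isolated)
Conditions: MeI, K2CO3, acetone, reflux; then 2 M aq NaOH, reflux
Reagents that add atoms: iodomethane, CI
Why: C-Alkylation of the 1,3-dicarbonyl anion followed by retro-Claisen loss of the formyl group as formate places the methyl at the carbon that step 1 activated.

Step 3
Reactants: 6 (5R)-2,5-dimethylcyclohexan-1-one; 7 (R)-1-phenylethylamine; 8 methyl vinyl ketone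
Product: 11 (2S,5R)-2,5-dimethyl-2-(3-oxobutyl)cyclohexan-1-one, via ketimine 9 (not isolated), via alkylated imine 10 (not isolated)
Conditions: (R)-1-phenylethylamine, TsOH (cat.), toluene, reflux (Dean–Stark); then methyl vinyl ketone, THF, rt; then 10% aq AcOH, rt
Reagents that add atoms: methyl vinyl ketone, CC(=O)C=C; water, O
Why: Michael addition of the more substituted secondary enamine tautomer of the chiral imine (aza-ene-like chair transition state with internal N–H transfer) occurs on the face away from the phenyl group, so the (R)-amine should set the (S)-quaternary carbon and override the weak bias of the remote ring methyl, which in turn makes the minor isomer a diastereomer that is removed by chromatography.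

Step 4
Reactants: 11 (2S,5R)-2,5-dimethyl-2-(3-oxobutyl)cyclohexan-1-one
Product: 12 (4aS,7R)-4a,7-dimethyl-4,4a,5,6,7,8-hexahydronaphthalen-2(3H)-one
Conditions: NaOMe, MeOH, 60 °C
Reagents that add atoms: none
Why: Intramolecular aldol condensation (second stage of the Robinson annulation) closes ring A as the conjugated octalone without touching either stereocenter.

Step 5
Reactants: 12 (4aS,7R)-4a,7-dimethyl-4,4a,5,6,7,8-hexahydronaphthalen-2(3H)-one; 13 isopropylmagnesium chloride
Product: 14 (2R,4aS,7R)-4a,7-dimethyl-2-(propan-2-yl)-2,3,4,4a,5,6,7,8-octahydronaphthalen-2-ol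
Conditions: i-PrMgCl, CeCl3, THF, −78 °C; pH 7 work-up
Reagents that add atoms: isopropylmagnesium chloride, CC(C)[Mg]Cl
Why: Organocerium 1,2-addition to the enone avoids conjugate addition, enolization and reduction, and axial attack on the half-chair from the face opposite the quasi-axial angular methyl should place the new hydroxyl cis to that methyl (2R), the minor epimer being separable.

Step 6
Reactants: 14 (2R,4aS,7R)-4a,7-dimethyl-2-(propan-2-yl)-2,3,4,4a,5,6,7,8-octahydronaphthalen-2-ol
Product: 16 (1S,2R,4aS,7R,8aR)-4a,7-dimethyl-2-(propan-2-yl)decahydronaphthalene-1,2,8a-triol, via osmate ester 15 (not isolated)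
Conditions: OsO4 (1 equiv), TMEDA, CH2Cl2, −78 °C; then aq Na2SO3, THF, 60 °C
Reagents that add atoms: osmium tetroxide, O=[Os](=O)(=O)=O
Why: Hydrogen-bond-directed syn dihydroxylation: the OsO4·TMEDA complex is bound by the allylic tertiary hydroxyl and delivers both oxygens to the olefin face that carries it, which should give the all-cis triol with a cis ring fusion (1S,8aR).

Step 7
Reactants: 16 (1S,2R,4aS,7R,8aR)-4a,7-dimethyl-2-(propan-2-yl)decahydronaphthalene-1,2,8a-triol
Product: 17 (1S,2R,4aS,7R,8aR)-2,8a-dihydroxy-4a,7-dimethyl-2-(propan-2-yl)decahydronaphthalen-1-yl methanesulfonate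
Conditions: MsCl, Et3N, CH2Cl2, −20 °C
Reagents that add atoms: methanesulfonyl chloride, CS(=O)(=O)Cl
Why: Sulfonylation (via sulfene) should take place only at the single secondary hydroxyl, the two tertiary hydroxyls being far slower.

Step 8
Reactants: 17 (1S,2R,4aS,7R,8aR)-2,8a-dihydroxy-4a,7-dimethyl-2-(propan-2-yl)decahydronaphthalen-1-yl methanesulfonate
Product: 18 (3R,3aR,6R,8aS)-3-hydroxy-6,8a-dimethyl-3-(propan-2-yl)octahydroazulen-4(1H)-one
Conditions: Et2AlCl (3.5 equiv), CH2Cl2, −78 to −20 °C; then aq KNaC4H4O6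
Reagents that add atoms: none
Why: Et2AlCl turns both tertiary hydroxyls into aluminium alkoxides and activates the mesylate, and the C-8a alkoxide then pushes the ring-fusion carbon C-4a from C-8a to C-1 with loss of mesylate in a concerted anti 1,2-shift; this is a pinacol-type (semipinacol) rearrangement of a 2-sulfonyloxy alcohol, the reaction type long used to turn decalin-1,8a-diol monosulfonates into hydroazulenones. The cyclopentane is closed by this 1,2-alkyl migration itself (C-4a bonds to C-1 as it leaves C-8a, so ring A contracts from six to five atoms), and the cycloheptanone arises in the same event by one-atom expansion of ring B, old C-1 being inserted between C-8a and C-4a. The new methine C-3a is set by inversion at the migration terminus (C-4a enters anti to the equatorial mesylate), the migrating quaternary carbon keeps its configuration and becomes C-8a, and C-3 is untouched, so the trans ring fusion and the cis relation of the C-3 hydroxyl to the C-8a methyl follow from the all-cis arrangement made in step 6. The step needs migration of C-4a in preference to C-3 (which the C-2 alkoxide could push) and to epoxide formation or elimination: in the cis-decalin chair with isopropyl, mesylate and the C-7 methyl equatorial, bonds C-8a–C-4a and C-2–C-3 are both antiperiplanar to C-1–O, but the migrating carbon is quaternary in the first case and primary in the second, the all-cis oxygens cannot close an epoxide from the back, and no anti hydrogen is available. Aluminium chelation of the aldolate formed is expected to suppress retro-aldol cleavage and epimerization at C-3a.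

Step 9
Reactants: 18 (3R,3aR,6R,8aS)-3-hydroxy-6,8a-dimethyl-3-(propan-2-yl)octahydroazulen-4(1H)-one
Product: 21 (3R,3aR,8aS)-3-hydroxy-6,8a-dimethyl-3-(propan-2-yl)-2,3,3a,7,8,8a-hexahydroazulen-4(1H)-one, via bis-silyl enol ether 19 (not isolated), via silyl ether enone 20 (not isolated)
Conditions: LiN(iPr)2 (2.5 equiv), Me3SiCl, THF, −78 to 0 °C; then Pd(OAc)2, MeCN, rt; then 1 M aq HCl, THF, 0 °C
Reagents that add atoms: none
Why: Saegusa–Ito oxidation: kinetic deprotonation should occur at the C-5 methylene and not at the hindered C-3a methine (so the ring fusion is not epimerized), the palladium enolate can only eliminate the C-6 hydrogen, which gives the trisubstituted enone and erases the auxiliary C-6 stereocenter, and the tertiary silyl ether falls off in the acidic work-up.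

Step 10
Reactants: 21 (3R,3aR,8aS)-3-hydroxy-6,8a-dimethyl-3-(propan-2-yl)-2,3,3a,7,8,8a-hexahydroazulen-4(1H)-one
Product: 22 (3R,3aS,4S,8aS)-6,8a-dimethyl-3-(propan-2-yl)-1,2,3,3a,4,7,8,8a-octahydroazulene-3,4-diol
Conditions: Me4NBH(OAc)3, MeCN/AcOH, −30 °C
Reagents that add atoms: none
Why: Evans–Saksena reduction: the C-3 hydroxyl exchanges onto boron and the alkoxy(diacetoxy)borohydride delivers hydride through a six-membered transition state to the ketone face on its own side, which should give 1,2-reduction to the anti-1,3-diol, i.e. the (4S) allylic alcohol with its oxygen cis to H-3a.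

Step 11
Reactants: 22 (3R,3aS,4S,8aS)-6,8a-dimethyl-3-(propan-2-yl)-1,2,3,3a,4,7,8,8a-octahydroazulene-3,4-diol; 23 4-[(tert-butyldimethylsilyl)oxy]benzoic acid
Product: 24 (3R,3aS,4S,8aS)-3-hydroxy-6,8a-dimethyl-3-(propan-2-yl)-1,2,3,3a,4,7,8,8a-octahydroazulen-4-yl 4-[(tert-butyldimethylsilyl)oxy]benzoate
Conditions: DCC, DMAP, CH2Cl2, rt
Reagents that add atoms: 4-[(tert-butyldimethylsilyl)oxy]benzoic acid, CC(C)(C)[Si](C)(C)Oc1ccc(cc1)C(O)=O
Why: Steglich esterification should acylate only the secondary allylic hydroxyl, the tertiary C-3 hydroxyl being inert, and the phenol is masked as its silyl ether so that the acid cannot condense with itself.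

Step 12
Reactants: 24 (3R,3aS,4S,8aS)-3-hydroxy-6,8a-dimethyl-3-(propan-2-yl)-1,2,3,3a,4,7,8,8a-octahydroazulen-4-yl 4-[(tert-butyldimethylsilyl)oxy]benzoate
Product: 25 (3R,3aS,4S,8aS)-3-hydroxy-6,8a-dimethyl-3-(propan-2-yl)-1,2,3,3a,4,7,8,8a-octahydroazulen-4-yl 4-hydroxybenzoate
Conditions: Bu4NF, AcOH, THF, 0 °C
Reagents that add atoms: none
Why: Fluoride cleavage of the aryl silyl ether, buffered with AcOH so that the phenoxide does not attack the ester, should release the phenol and give the target.

**Compound list**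

1 | (R)-3-methylcyclohexanone | C[C@@H]1CCCC(=O)C1 | starting material
2 | ethyl formate | CCOC=O | starting material
3 | (5R)-2-(hydroxymethylidene)-5-methylcyclohexan-1-one | O/C=C1/CC[C@@H](C)CC1=O | intermediate
4 | iodomethane | CI | starting material
5 | (4R)-1,4-dimethyl-2-oxocyclohexane-1-carbaldehyde (C-1 epimers; not isolated) | O=CC1(C)CC[C@@H](C)CC1=O | intermediate
6 | (5R)-2,5-dimethylcyclohexan-1-one (C-2 epimers) | CC1CC[C@@H](C)CC1=O | intermediate
7 | (R)-1-phenylethylamine | C[C@@H](N)c1ccccc1 | starting material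
8 | methyl vinyl ketone | CC(=O)C=C | starting material
9 | (5R)-2,5-dimethyl-N-[(1R)-1-phenylethyl]cyclohexan-1-imine (not isolated) | C[C@@H](N=C1C[C@H](C)CCC1C)c1ccccc1 | intermediate
10 | 4-[(1S,4R)-1,4-dimethyl-2-{[(1R)-1-phenylethyl]imino}cyclohexyl]butan-2-one (not isolated) | C[C@@H](N=C1C[C@H](C)CC[C@@]1(C)CCC(C)=O)c1ccccc1 | intermediate
11 | (2S,5R)-2,5-dimethyl-2-(3-oxobutyl)cyclohexan-1-one | O=C1[C@](C)(CCC(C)=O)CC[C@@H](C)C1 | intermediate
12 | (4aS,7R)-4a,7-dimethyl-4,4a,5,6,7,8-hexahydronaphthalen-2(3H)-one | O=C1CC[C@]2(C)CC[C@@H](C)CC2=C1 | intermediate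
13 | isopropylmagnesium chloride | CC(C)[Mg]Cl | starting material
14 | (2R,4aS,7R)-4a,7-dimethyl-2-(propan-2-yl)-2,3,4,4a,5,6,7,8-octahydronaphthalen-2-ol (hydroxyl cis to the angular methyl) | CC(C)[C@]1(O)CC[C@]2(C)CC[C@@H](C)CC2=C1 | intermediate
15 | cyclic osmate ester of 16 at O-1 and O-8a, TMEDA complex (not isolated) | CC(C)[C@]1(O)CC[C@]2(C)CC[C@@H](C)C[C@@]23O[Os](=O)(=O)O[C@@H]13.CN(C)CCN(C)C | intermediate
16 | (1S,2R,4aS,7R,8aR)-4a,7-dimethyl-2-(propan-2-yl)decahydronaphthalene-1,2,8a-triol (three hydroxyls and angular methyl all cis) | CC(C)[C@]1(O)CC[C@]2(C)CC[C@@H](C)C[C@]2(O)[C@H]1O | intermediate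
17 | (1S,2R,4aS,7R,8aR)-2,8a-dihydroxy-4a,7-dimethyl-2-(propan-2-yl)decahydronaphthalen-1-yl methanesulfonate | CC(C)[C@]1(O)CC[C@]2(C)CC[C@@H](C)C[C@]2(O)[C@H]1OS(C)(=O)=O | intermediate
18 | (3R,3aR,6R,8aS)-3-hydroxy-6,8a-dimethyl-3-(propan-2-yl)octahydroazulen-4(1H)-one (trans-fused) | C[C@H]1CC(=O)[C@@H]2[C@@](C)(CC1)CC[C@@]2(O)C(C)C | intermediate
19 | bis(trimethylsilyl) derivative of 18: C-4/C-5 silyl enol ether and 3-O-silyl ether, configurations as in 18 (not isolated) | C[C@H]1C=C(O[Si](C)(C)C)[C@@H]2[C@@](C)(CC1)CC[C@@]2(O[Si](C)(C)C)C(C)C | intermediate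
20 | (3R,3aR,8aS)-6,8a-dimethyl-3-(propan-2-yl)-3-[(trimethylsilyl)oxy]-2,3,3a,7,8,8a-hexahydroazulen-4(1H)-one (not isolated) | CC1=CC(=O)[C@@H]2[C@@](C)(CC1)CC[C@@]2(O[Si](C)(C)C)C(C)C | intermediate
21 | (3R,3aR,8aS)-3-hydroxy-6,8a-dimethyl-3-(propan-2-yl)-2,3,3a,7,8,8a-hexahydroazulen-4(1H)-one | CC1=CC(=O)[C@@H]2[C@@](C)(CC1)CC[C@@]2(O)C(C)C | intermediate
22 | (3R,3aS,4S,8aS)-6,8a-dimethyl-3-(propan-2-yl)-1,2,3,3a,4,7,8,8a-octahydroazulene-3,4-diol | CC1=C[C@H](O)[C@@H]2[C@@](C)(CC1)CC[C@@]2(O)C(C)C | intermediate
23 | 4-[(tert-butyldimethylsilyl)oxy]benzoic acid | CC(C)(C)[Si](C)(C)Oc1ccc(cc1)C(O)=O | starting material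
24 | (3R,3aS,4S,8aS)-3-hydroxy-6,8a-dimethyl-3-(propan-2-yl)-1,2,3,3a,4,7,8,8a-octahydroazulen-4-yl 4-[(tert-butyldimethylsilyl)oxy]benzoate | CC1=C[C@H](OC(=O)c2ccc(O[Si](C)(C)C(C)(C)C)cc2)[C@@H]2[C@@](C)(CC1)CC[C@@]2(O)C(C)C | intermediate
25 | (3R,3aS,4S,8aS)-3-hydroxy-6,8a-dimethyl-3-(propan-2-yl)-1,2,3,3a,4,7,8,8a-octahydroazulen-4-yl 4-hydroxybenzoate | CC1=C[C@H](OC(=O)c2ccc(O)cc2)[C@@H]2[C@@](C)(CC1)CC[C@@]2(O)C(C)C | target

**Step count**

Total: 12 steps. Longest linear sequence: 12 steps (1 to 25).

**Steps most likely to fail, with fallbacks**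

Step 8 (key step). The C-2 alkoxide may push C-3 instead (ring contraction without ring expansion), or the non-conjugated aldol may revert or epimerize at C-3a before work-up. The fallback runs the shift on a substrate whose C-8a carbinol is allylic, so that only the desired migration ends in a conjugated enone. It sets out from octalone 12 and returns at enone 21, so step 9 falls away. Chloranil in refluxing t-BuOH should give the linear dienone (4aS)-4a,7-dimethyl-4,4a,5,6-tetrahydronaphthalen-2(3H)-one F1. Addition of i-PrMgCl/CeCl3 should give the dienol (2R,4aS)-4a,7-dimethyl-2-(propan-2-yl)-2,3,4,4a,5,6-hexahydronaphthalen-2-ol F2. OsO4·TMEDA, guided by the hydroxyl to the nearer double bond, should give the TMEDA-complexed cyclic osmate ester F3, and cleavage with aq Na2SO3 the triol (1S,2R,4aS,8aR)-4a,7-dimethyl-2-(propan-2-yl)-1,2,3,4,4a,5,6,8a-octahydronaphthalene-1,2,8a-triol F4. MsCl/Et3N should give the C-1 monomesylate of that triol F5, and Et2AlCl should then give 21 directly.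

Step 5. The bulky reagent may attack syn to the angular methyl (poor facial selectivity), or enolize or reduce the enone. The fallback uses a temporary oxirane as the control element; it sets out from 12 and returns at 14. NaOH/H2O2 (MeOH, 0 °C) should give the epoxy ketone with the oxide cis to the angular methyl, (1R,4aS,7R,8aR)-1,8a-epoxy-4a,7-dimethyloctahydronaphthalen-2(1H)-one F6. Addition of i-PrMgCl/CeCl3 anti to the oxirane should give the cis-epoxy alcohol (1S,2R,4aS,7R,8aR)-1,8a-epoxy-4a,7-dimethyl-2-(propan-2-yl)decahydronaphthalen-2-ol F7. Deoxygenation of the oxirane with WCl6/n-BuLi (THF) restores the olefin and gives 14.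

Step 10. The hindered tertiary hydroxyl may exchange too slowly onto boron, so that undirected hydride attack from the opposite face competes. The fallback makes the other epimer on purpose and inverts it in the esterification; it sets out from 21 and returns at 24. Luche reduction (NaBH4, CeCl3, MeOH, −78 °C), which should attack the face away from the angular methyl and the C-3 hydroxyl, gives (3R,3aS,4R,8aS)-6,8a-dimethyl-3-(propan-2-yl)-1,2,3,3a,4,7,8,8a-octahydroazulene-3,4-diol F8. Mitsunobu esterification of this diol with acid 23 (PPh3, diisopropyl azodicarboxylate, THF) inverts C-4 and gives 24.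

**Further compounds**

F1 | step 8 | (4aS)-4a,7-dimethyl-4,4a,5,6-tetrahydronaphthalen-2(3H)-one | O=C1CC[C@]2(C)CCC(C)=CC2=C1
F2 | step 8 | (2R,4aS)-4a,7-dimethyl-2-(propan-2-yl)-2,3,4,4a,5,6-hexahydronaphthalen-2-ol | CC(C)[C@]1(O)CC[C@]2(C)CCC(C)=CC2=C1
F3 | step 8 | cyclic osmate ester of F4 at O-1 and O-8a, TMEDA complex | CC(C)[C@]1(O)CC[C@]2(C)CCC(C)=C[C@@]23O[Os](=O)(=O)O[C@@H]13.CN(C)CCN(C)C
F4 | step 8 | (1S,2R,4aS,8aR)-4a,7-dimethyl-2-(propan-2-yl)-1,2,3,4,4a,5,6,8a-octahydronaphthalene-1,2,8a-triol | CC(C)[C@]1(O)CC[C@]2(C)CCC(C)=C[C@]2(O)[C@H]1O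
F5 | step 8 | (1S,2R,4aS,8aR)-2,8a-dihydroxy-4a,7-dimethyl-2-(propan-2-yl)-1,2,3,4,4a,5,6,8a-octahydronaphthalen-1-yl methanesulfonate | CC(C)[C@]1(O)CC[C@]2(C)CCC(C)=C[C@]2(O)[C@H]1OS(C)(=O)=O
F6 | step 5 | (1R,4aS,7R,8aR)-1,8a-epoxy-4a,7-dimethyloctahydronaphthalen-2(1H)-one | O=C1CC[C@]2(C)CC[C@@H](C)C[C@@]23O[C@@H]13
F7 | step 5 | (1S,2R,4aS,7R,8aR)-1,8a-epoxy-4a,7-dimethyl-2-(propan-2-yl)decahydronaphthalen-2-ol | CC(C)[C@]1(O)CC[C@]2(C)CC[C@@H](C)C[C@@]23O[C@@H]13
F8 | step 10 | (3R,3aS,4R,8aS)-6,8a-dimethyl-3-(propan-2-yl)-1,2,3,3a,4,7,8,8a-octahydroazulene-3,4-diol | CC1=C[C@@H](O)[C@@H]2[C@@](C)(CC1)CC[C@@]2(O)C(C)C
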